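**Retrosynthetic overview**

- Numbering used: ring A = C1–C6 (octyl chain on C1), ring B = C4, C5, C7, C12, ring C = C7, C8, C11, C12, ring D = C8, C9, C10, C11. The glyceryl ether is cut at the O–CH2 bond of the chain, giving a ladderanyl-octyl mesylate and 1,3-O-benzylidene glycerol.
- Ring D is closed last by forming C9–C10 from a cis bis(iodomethyl) pair on C8/C11. Ring C comes from a [2+2] photocycloaddition of maleic anhydride across a C7=C12 cyclobutene (bonds C7–C8 and C11–C12).
- The cyclobutene is made from a C12 ketone (Shapiro olefination). C1 is set by hydrogenating a C1=C2 alkene from the face of ring A remote from ring B.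
- The strategy rests on the cis C4–C5 fusion of ring A to ring B with the chain-bearing C1 placed 1,4 to C4. This is the retron of an enantioselective Diels–Alder reaction between cyclobut-2-enone (C12, C4, C5, C7) and a 2-alkylbuta-1,3-diene (C3, C2, C1, C6), forming C3–C4 and C5–C6.
- Ring order: B (already in cyclobutenone) → A (key step) → C → D.

Key step: step 5

Assumption: the sense of induction of the proline-derived oxazaborolidine–AlBr3 catalyst with cyclobut-2-enone is taken to give the (1R,6R) adduct with the (R)-catalyst; if a test reaction shows the opposite sense, the (S)-catalyst is used and nothing else changes.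

**Route**

Step 1
Reactants: 1 dec-9-yn-1-ol
Product: 2 tert-butyl(dec-9-yn-1-yloxy)dimethylsilane
Conditions: TBSCl, imidazole, CH2Cl2, 0 °C → rt
Reagents that add atoms: tert-butyldimethylsilyl chloride, CC(C)(C)[Si](C)(C)Cl
Why: Imidazole-promoted O-silylation of a primary alcohol; the terminal alkyne is untouched.

Step 2
Reactants: 2 tert-butyl(dec-9-yn-1-yloxy)dimethylsilane
Product: 3 tert-butyldimethyl[(9-methylideneundec-10-en-1-yl)oxy]silane [2-(8-tert-butyldimethylsilyloxyoctyl)buta-1,3-diene]
Conditions: ethylene (4 atm), second-generation Grubbs catalyst RuCl2(=CHPh)(PCy3)(H2IMes) (5 mol%), CH2Cl2, rt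
Reagents that add atoms: ethylene, C=C
Why: Ethylene–alkyne cross enyne metathesis, in which the ruthenium methylidene adds to the terminal alkyne and the resulting vinylcarbene is turned over by ethylene, should give the 2-substituted 1,3-diene; no stereocentre is formed.

Step 3
Reactants: 4 3-oxocyclobutane-1-carboxylic acid
Product: 5 3-bromocyclobutan-1-one
Conditions: HgO, Br2, MgSO4, CH2Cl2, reflux
Reagents that add atoms: bromine, BrBr
Why: Cristol–Firth variant of the Hunsdiecker bromodecarboxylation (acyl hypobromite, loss of CO2, bromine capture by the cyclobutyl radical), which tolerates the ring ketone.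

Step 4
Reactants: 5 3-bromocyclobutan-1-one
Product: 6 cyclobut-2-en-1-one
Conditions: n-Bu3N, rt, reduced pressure, product collected at −78 °C and kept as a cold CH2Cl2 solution
Reagents that add atoms: none
Why: Amine-mediated E1cB dehydrobromination of a β-bromo ketone; removing the volatile enone from the ammonium salt as it forms and keeping it cold limits its polymerisation.

Step 5
Reactants: 6 cyclobut-2-en-1-one; 3 tert-butyldimethyl[(9-methylideneundec-10-en-1-yl)oxy]silane
Product: 7 (1R,6R)-3-[8-(tert-butyldimethylsilyloxy)octyl]bicyclo[4.2.0]oct-3-en-7-one (cis ring fusion)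
Conditions: (3aR)-1-(2-methylphenyl)-3,3-diphenyltetrahydro-1H,3H-pyrrolo[1,2-c][1,3,2]oxazaborole (20 mol%), AlBr3 (16 mol%), CH2Cl2, −78 °C, slow addition of 6 (1.5 equiv)
Reagents that add atoms: none
Why: The AlBr3-activated oxazaborolidine binds the carbonyl oxygen of 6 and lowers the LUMO of the strained enone, which adds to the s-cis diene 3 through a concerted but asynchronous [4+2] transition state in which the C5–C6 bond (enone β-carbon to the diene terminus next to the alkyl-bearing carbon) is more advanced than C3–C4. The closest known reaction type is the Lewis acid-catalysed Diels–Alder reaction of cyclobut-2-enone with acyclic dienes, combined with the chiral oxazaborolidine-catalysed Diels–Alder reaction of cyclic enones. Ring A is closed by intermolecular [4+2] cycloaddition, both σ-bonds forming in one step onto the preformed ring B, whose carbonyl carbon becomes C12. C4 and C5 are created together and must be cis because both bonds form on one face of the cis ring alkene; their absolute configuration is controlled by the catalyst, whose aryl group covers one face of the bound enone. The step needs para regioselectivity and enantioface selectivity: the first follows from the larger HOMO coefficient at the CH2 terminus attached to the substituted diene carbon meeting the Lewis acid-enhanced LUMO coefficient at the enone β-carbon, the second from single-point coordination of the unhindered cyclobutenone carbonyl. Relief of ring strain in the transition state makes 6 reactive enough for an unactivated 2-alkyldiene at −78 °C, where its polymerisation is slow.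

Step 6
Reactants: 7 (1R,6R)-3-[8-(tert-butyldimethylsilyloxy)octyl]bicyclo[4.2.0]oct-3-en-7-one
Product: 8 (1R,3S,6R)-3-[8-(tert-butyldimethylsilyloxy)octyl]bicyclo[4.2.0]octan-7-one (chain cis to the four-membered ring)
Conditions: H2 (1 atm), 5% Pt/C, EtOAc, rt
Reagents that add atoms: none
Why: Heterogeneous catalytic hydrogenation should add H2 syn to C1=C2 from the convex face of the cis-fused bicycle, the face of ring A that carries H4 and H5 and is remote from the pseudo-axial ring B carbons C7 and C12, so H1 ends cis to H4/H5 and the chain cis to ring B; Pt is chosen over Pd to limit double-bond migration, and the cyclobutanone and silyl ether are inert in EtOAc.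

Step 7
Reactants: 8 (1R,3S,6R)-3-[8-(tert-butyldimethylsilyloxy)octyl]bicyclo[4.2.0]octan-7-one
Product: 9 N'-{(1R,3S,6R)-3-[8-(tert-butyldimethylsilyloxy)octyl]bicyclo[4.2.0]octan-7-ylidene}-4-methylbenzenesulfonohydrazide (C=N geometry not defined)
Conditions: TsNHNH2, EtOH, rt
Reagents that add atoms: 4-methylbenzenesulfonohydrazide, Cc1ccc(cc1)S(=O)(=O)NN
Why: Condensation of the strained, unhindered cyclobutanone with tosylhydrazide needs no acid, so the silyl ether survives, and C4 cannot epimerise to a trans-fused bicycle.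

Step 8
Reactants: 9 the tosylhydrazone of step 7
Product: 11 tert-butyl({8-[(1R,3S,6S)-bicyclo[4.2.0]oct-7-en-3-yl]octyl}oxy)dimethylsilane, via cyclobutenyllithium 10 (not isolated)
Conditions: n-BuLi (2.5 equiv), TMEDA, THF, −78 °C → rt; then H2O
Reagents that add atoms: none
Why: Shapiro reaction, in which N–H and then α-deprotonation at the less substituted C7 methylene (not the C4 methine) is followed by loss of sulfinate and N2 to give the C12 vinyllithium, protonated on quench to the C7=C12 cyclobutene without touching C4, C5 or C1.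

Step 9
Reactants: 11 tert-butyl({8-[(1R,3S,6S)-bicyclo[4.2.0]oct-7-en-3-yl]octyl}oxy)dimethylsilane; 12 maleic anhydride
Product: 13 (1R,2S,3R,4S,5R,6S,8S)-8-[8-(tert-butyldimethylsilyloxy)octyl]tricyclo[4.4.0.0^2,5]decane-3,4-dicarboxylic anhydride (all ring fusions cis; ring A and ring C anti across ring B; anhydride ring anti to ring B across ring C)
Conditions: acetophenone (sensitizer), EtOAc, hν (medium-pressure Hg lamp, Pyrex), 0 °C
Reagents that add atoms: none
Why: Triplet-sensitised [2+2] photocycloaddition of maleic anhydride to the strained cyclobutene forms C7–C8 and C11–C12 via a 1,4-biradical; attack on the exo face of the cyclobutene (anti to ring A) sets C7 and C12, and closure with the cis anhydride ring turned away from ring B sets C8 and C11, giving the cis,anti,cis arrangement.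

Step 10
Reactants: 13 the anhydride of step 9
Product: 14 {(1R,2S,3R,4S,5R,6S,8S)-8-[8-(tert-butyldimethylsilyloxy)octyl]tricyclo[4.4.0.0^2,5]decane-3,4-diyl}dimethanol (the two CH2OH groups cis to each other)
Conditions: LiAlH4, THF, 0 °C → 40 °C; aqueous work-up
Reagents that add atoms: none
Why: Hydride reduction of a cyclic anhydride to the 1,4-diol; C8 and C11 are not epimerised and the primary silyl ether is stable to LiAlH4.

Step 11
Reactants: 14 the diol of step 10
Product: 15 the bis(methanesulfonate) of diol 14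
Conditions: MsCl, Et3N, CH2Cl2, 0 °C
Reagents that add atoms: methanesulfonyl chloride, CS(=O)(=O)Cl
Why: Fast double sulfonylation of the two primary alcohols (via sulfene) at 0 °C should outrun cyclic ether formation between the cis CH2OH groups.

Step 12
Reactants: 15 the bis(methanesulfonate) of step 11
Product: 16 tert-butyl({8-[(1R,2S,3R,4S,5R,6S,8S)-3,4-bis(iodomethyl)tricyclo[4.4.0.0^2,5]decan-8-yl]octyl}oxy)dimethylsilane
Conditions: NaI, NaHCO3, acetone, reflux
Reagents that add atoms: sodium iodide, [Na+].[I-]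
Why: Finkelstein SN2 displacement at two primary carbons, driven by precipitation of sodium methanesulfonate; no stereocentre is involved.

Step 13
Reactants: 16 the diiodide of step 12
Product: 18 tert-butyldimethyl({8-[(1R,2S,3S,6R,7R,8S,10S)-tetracyclo[6.4.0.0^2,7.0^3,6]dodecan-10-yl]octyl}oxy)silane, via iodoalkyllithium 17 (not isolated)
Conditions: t-BuLi (2.2 equiv), n-pentane/Et2O (3:2), −78 °C → rt
Reagents that add atoms: none
Why: Lithium–iodine exchange at one primary iodide followed by intramolecular SN2 displacement of the neighbouring cis CH2I (the known t-BuLi cyclisation of 1,4-diiodides to cyclobutanes, an intramolecular Wurtz-type coupling) forms C9–C10 and closes ring D; the cis pair on ring C is held within bonding distance, the second equivalent of t-BuLi destroys the tert-butyl iodide formed, and no stereocentre changes.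

Step 14
Reactants: 18 the silyl ether of step 13
Product: 19 8-[(1R,2S,3S,6R,7R,8S,10S)-tetracyclo[6.4.0.0^2,7.0^3,6]dodecan-10-yl]octan-1-ol
Conditions: Bu4NF, THF, rt
Reagents that add atoms: none
Why: Fluoride-induced desilylation of a primary TBS ether; the saturated hydrocarbon core is inert.

Step 15
Reactants: 19 the alcohol of step 14
Product: 20 8-[(1R,2S,3S,6R,7R,8S,10S)-tetracyclo[6.4.0.0^2,7.0^3,6]dodecan-10-yl]octyl methanesulfonate
Conditions: MsCl, Et3N, CH2Cl2, 0 °C
Reagents that add atoms: methanesulfonyl chloride, CS(=O)(=O)Cl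
Why: Standard mesylation of a primary alcohol to give an SN2-competent electrophile.

Step 16
Reactants: 21 cis-2-phenyl-1,3-dioxan-5-ol (1,3-O-benzylidene glycerol); 20 the mesylate of step 15
Product: 23 cis-2-phenyl-5-({8-[(1R,2S,3S,6R,7R,8S,10S)-tetracyclo[6.4.0.0^2,7.0^3,6]dodecan-10-yl]octyl}oxy)-1,3-dioxane, via sodium alkoxide 22 (not isolated)
Conditions: NaH, DMF, 0 °C → rt; then 20, 50 °C
Reagents that add atoms: none
Why: Williamson etherification of a secondary sodium alkoxide with a primary mesylate (SN2); the acetal is stable to base and is chosen so that the final deprotection needs no hydrogenolysis catalyst near the strained cyclobutane bonds.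

Step 17
Reactants: 23 the benzylidene acetal of step 16
Product: 24 2-({8-[(1R,2S,3S,6R,7R,8S,10S)-tetracyclo[6.4.0.0^2,7.0^3,6]dodecan-10-yl]octyl}oxy)propane-1,3-diol (target)
Conditions: 1 M HCl, THF/H2O, 40 °C
Reagents that add atoms: none
Why: Acid-catalysed acetal hydrolysis releases the 1,3-diol and benzaldehyde; the dialkyl ether and the saturated ladderane are inert to dilute acid, and the glycerol carbon is not stereogenic.

**Compound list**

1 | dec-9-yn-1-ol | OCCCCCCCCC#C | starting material
2 | tert-butyl(dec-9-yn-1-yloxy)dimethylsilane | CC(C)(C)[Si](C)(C)OCCCCCCCCC#C | intermediate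
3 | tert-butyldimethyl[(9-methylideneundec-10-en-1-yl)oxy]silane | C=CC(=C)CCCCCCCCO[Si](C)(C)C(C)(C)C | intermediate
4 | 3-oxocyclobutane-1-carboxylic acid | O=C1CC(C1)C(=O)O | starting material
5 | 3-bromocyclobutan-1-one | O=C1CC(Br)C1 | intermediate
6 | cyclobut-2-en-1-one | O=C1C=CC1 | intermediate
7 | (1R,6R)-3-[8-(tert-butyldimethylsilyloxy)octyl]bicyclo[4.2.0]oct-3-en-7-one | CC(C)(C)[Si](C)(C)OCCCCCCCCC1=CC[C@@H]2[C@H](C1)CC2=O | intermediate
8 | (1R,3S,6R)-3-[8-(tert-butyldimethylsilyloxy)octyl]bicyclo[4.2.0]octan-7-one | CC(C)(C)[Si](C)(C)OCCCCCCCC[C@H]1CC[C@@H]2[C@H](C1)CC2=O | intermediate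
9 | N'-{(1R,3S,6R)-3-[8-(tert-butyldimethylsilyloxy)octyl]bicyclo[4.2.0]octan-7-ylidene}-4-methylbenzenesulfonohydrazide | CC(C)(C)[Si](C)(C)OCCCCCCCC[C@H]1CC[C@@H]2[C@H](C1)CC2=NNS(=O)(=O)c1ccc(C)cc1 | intermediate
10 | 7-lithio derivative of 11 (lithium on C12 of the cyclobutene) | CC(C)(C)[Si](C)(C)OCCCCCCCC[C@H]1CC[C@@H]2[C@H](C1)C=C2[Li] | intermediate (not isolated)
11 | tert-butyl({8-[(1R,3S,6S)-bicyclo[4.2.0]oct-7-en-3-yl]octyl}oxy)dimethylsilane | CC(C)(C)[Si](C)(C)OCCCCCCCC[C@H]1CC[C@@H]2[C@H](C1)C=C2 | intermediate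
12 | maleic anhydride | O=C1OC(=O)C=C1 | starting material
13 | (1R,2S,3R,4S,5R,6S,8S)-8-[8-(tert-butyldimethylsilyloxy)octyl]tricyclo[4.4.0.0^2,5]decane-3,4-dicarboxylic anhydride | CC(C)(C)[Si](C)(C)OCCCCCCCC[C@H]1CC[C@@H]2[C@H](C1)[C@H]1[C@@H]3C(=O)OC(=O)[C@@H]3[C@@H]21 | intermediate
14 | {(1R,2S,3R,4S,5R,6S,8S)-8-[8-(tert-butyldimethylsilyloxy)octyl]tricyclo[4.4.0.0^2,5]decane-3,4-diyl}dimethanol | CC(C)(C)[Si](C)(C)OCCCCCCCC[C@H]1CC[C@@H]2[C@H](C1)[C@H]1[C@H](CO)[C@H](CO)[C@@H]21 | intermediate
15 | bis(methanesulfonate) of 14 | CC(C)(C)[Si](C)(C)OCCCCCCCC[C@H]1CC[C@@H]2[C@H](C1)[C@H]1[C@H](COS(C)(=O)=O)[C@H](COS(C)(=O)=O)[C@@H]21 | intermediate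
16 | tert-butyl({8-[(1R,2S,3R,4S,5R,6S,8S)-3,4-bis(iodomethyl)tricyclo[4.4.0.0^2,5]decan-8-yl]octyl}oxy)dimethylsilane | CC(C)(C)[Si](C)(C)OCCCCCCCC[C@H]1CC[C@@H]2[C@H](C1)[C@H]1[C@H](CI)[C@H](CI)[C@@H]21 | intermediate
17 | monolithio compound from 16 (one CH2Li, one CH2I, cis on ring C) | CC(C)(C)[Si](C)(C)OCCCCCCCC[C@H]1CC[C@@H]2[C@H](C1)[C@H]1[C@H](C[Li])[C@H](CI)[C@@H]21 | intermediate (not isolated)
18 | tert-butyldimethyl({8-[(1R,2S,3S,6R,7R,8S,10S)-tetracyclo[6.4.0.0^2,7.0^3,6]dodecan-10-yl]octyl}oxy)silane | CC(C)(C)[Si](C)(C)OCCCCCCCC[C@H]1CC[C@@H]2[C@H](C1)[C@H]1[C@@H]3CC[C@@H]3[C@@H]21 | intermediate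
19 | 8-[(1R,2S,3S,6R,7R,8S,10S)-tetracyclo[6.4.0.0^2,7.0^3,6]dodecan-10-yl]octan-1-ol | OCCCCCCCC[C@H]1CC[C@@H]2[C@H](C1)[C@H]1[C@@H]3CC[C@@H]3[C@@H]21 | intermediate
20 | 8-[(1R,2S,3S,6R,7R,8S,10S)-tetracyclo[6.4.0.0^2,7.0^3,6]dodecan-10-yl]octyl methanesulfonate | CS(=O)(=O)OCCCCCCCC[C@H]1CC[C@@H]2[C@H](C1)[C@H]1[C@@H]3CC[C@@H]3[C@@H]21 | intermediate
21 | cis-2-phenyl-1,3-dioxan-5-ol | O[C@H]1CO[C@@H](c2ccccc2)OC1 | starting material
22 | sodium cis-2-phenyl-1,3-dioxan-5-olate | [Na+].[O-][C@H]1CO[C@@H](c2ccccc2)OC1 | intermediate (not isolated)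
23 | cis-2-phenyl-5-({8-[(1R,2S,3S,6R,7R,8S,10S)-tetracyclo[6.4.0.0^2,7.0^3,6]dodecan-10-yl]octyl}oxy)-1,3-dioxane | C(CCCCCCCO[C@H]1CO[C@@H](c2ccccc2)OC1)[C@H]1CC[C@@H]2[C@H](C1)[C@H]1[C@@H]3CC[C@@H]3[C@@H]21 | intermediate
24 | 2-({8-[(1R,2S,3S,6R,7R,8S,10S)-tetracyclo[6.4.0.0^2,7.0^3,6]dodecan-10-yl]octyl}oxy)propane-1,3-diol | OCC(CO)OCCCCCCCC[C@H]1CC[C@@H]2[C@H](C1)[C@H]1[C@@H]3CC[C@@H]3[C@@H]21 | target

**Step count**

Total: 17 steps. Longest linear sequence: 15 steps (steps 1, 2 and 5–17 from 1; the branch from 4 through steps 3, 4 and 5–17 is equally long).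

**Steps most likely to fail, with fallbacks**

Step 5. The risk is insufficient enantioface discrimination at the small, flat cyclobutenone, or polymerisation of the dienophile outrunning the catalysed cycloaddition. The fallback separates ring construction from enantiocontrol; it sets out from 6 and 3 and returns at 7. An achiral ZnCl2-promoted Diels–Alder reaction in CH2Cl2 should give the racemic ketone F1. NaBH4 in MeOH at −40 °C, attacking the convex face, should give the racemic endo alcohol F2. Burkholderia cepacia lipase with vinyl acetate in t-BuOMe is expected, from the usual size-based enantiopreference of lipases for secondary alcohols, to acetylate the (7R) enantiomer to the acetate F3 and leave the (1R,6R,7S) alcohol F4. After chromatographic separation, F4 is oxidised with Dess–Martin periodinane in CH2Cl2 to 7.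

Step 6. The risk is poor facial selectivity in hydrogen delivery to C1=C2, or double-bond migration on the metal before reduction. The fallback raises the steric bias of the substrate before hydrogenation; it sets out from 7 and returns at 8. LiBH(s-Bu)3 in THF at −78 °C should give the endo alcohol F4 (the compound already met in the fallback above). Pivaloyl chloride, pyridine and DMAP convert it into the pivalate F5, whose ester group lies over the concave face of ring A and should reinforce delivery from the convex face. Hydrogenation (H2, Pt/C, EtOAc) should then give the saturated pivalate F6. i-Bu2AlH in CH2Cl2 at −78 °C releases the saturated alcohol F7, and Dess–Martin oxidation returns ketone 8.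

Step 13. The risk is a second lithium–iodine exchange, or strain-driven ring opening of the cyclobutylcarbinyllithium, competing with closure of the four-membered ring. The fallback closes ring D by sulfur extrusion instead of carbanion alkylation; it sets out from 15 and returns at 18. Na2S·9H2O in DMF at 50 °C should give the thiolane F8. N-Chlorosuccinimide in CCl4 gives the α-chloro sulfide F9 (chlorine on C9 or C10; both lead to the same alkene). mCPBA in CH2Cl2 at 0 °C gives the α-chloro sulfone F10. KOt-Bu in THF effects the Ramberg–Bäcklund contraction to the C9=C10 cyclobutene F11. Diimide, generated from dipotassium azodicarboxylate and AcOH in MeOH, reduces the strained alkene to 18 without a hydrogenolysis catalyst.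

**Further compounds**

F1 | step 5 | racemic cis-3-[8-(tert-butyldimethylsilyloxy)octyl]bicyclo[4.2.0]oct-3-en-7-one (both enantiomers written) | CC(C)(C)[Si](C)(C)OCCCCCCCCC1=CC[C@@H]2[C@H](C1)CC2=O.CC(C)(C)[Si](C)(C)OCCCCCCCCC1=CC[C@H]2[C@@H](C1)CC2=O
F2 | step 5 | racemic (1R*,6R*,7S*)-3-[8-(tert-butyldimethylsilyloxy)octyl]bicyclo[4.2.0]oct-3-en-7-ol, endo alcohol (both enantiomers written) | CC(C)(C)[Si](C)(C)OCCCCCCCCC1=CC[C@@H]2[C@H](C1)C[C@@H]2O.CC(C)(C)[Si](C)(C)OCCCCCCCCC1=CC[C@H]2[C@@H](C1)C[C@H]2O
F3 | step 5 | (1S,6S,7R)-3-[8-(tert-butyldimethylsilyloxy)octyl]bicyclo[4.2.0]oct-3-en-7-yl acetate | CC(C)(C)[Si](C)(C)OCCCCCCCCC1=CC[C@H]2[C@@H](C1)C[C@H]2OC(C)=O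
F4 | step 5 | (1R,6R,7S)-3-[8-(tert-butyldimethylsilyloxy)octyl]bicyclo[4.2.0]oct-3-en-7-ol | CC(C)(C)[Si](C)(C)OCCCCCCCCC1=CC[C@@H]2[C@H](C1)C[C@@H]2O
F5 | step 6 | (1R,6R,7S)-3-[8-(tert-butyldimethylsilyloxy)octyl]bicyclo[4.2.0]oct-3-en-7-yl 2,2-dimethylpropanoate | CC(C)(C)[Si](C)(C)OCCCCCCCCC1=CC[C@@H]2[C@H](C1)C[C@@H]2OC(=O)C(C)(C)C
F6 | step 6 | (1R,3S,6R,7S)-3-[8-(tert-butyldimethylsilyloxy)octyl]bicyclo[4.2.0]octan-7-yl 2,2-dimethylpropanoate | CC(C)(C)[Si](C)(C)OCCCCCCCC[C@H]1CC[C@@H]2[C@H](C1)C[C@@H]2OC(=O)C(C)(C)C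
F7 | step 6 | (1R,3S,6R,7S)-3-[8-(tert-butyldimethylsilyloxy)octyl]bicyclo[4.2.0]octan-7-ol | CC(C)(C)[Si](C)(C)OCCCCCCCC[C@H]1CC[C@@H]2[C@H](C1)C[C@@H]2O
F8 | step 13 | cyclic sulfide in which sulfur bridges C9 and C10 (tetrahydrothiophene in place of ring D, otherwise as 18) | CC(C)(C)[Si](C)(C)OCCCCCCCC[C@H]1CC[C@@H]2[C@H](C1)[C@H]1[C@@H]3CSC[C@@H]3[C@@H]21
F9 | step 13 | α-chloro sulfide from F8 (one regioisomer written, configuration at the chlorinated carbon not defined) | CC(C)(C)[Si](C)(C)OCCCCCCCC[C@H]1CC[C@@H]2[C@H](C1)[C@H]1[C@@H]3C(Cl)SC[C@@H]3[C@@H]21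
F10 | step 13 | α-chloro sulfone from F9 (one regioisomer written, configuration at the chlorinated carbon not defined) | CC(C)(C)[Si](C)(C)OCCCCCCCC[C@H]1CC[C@@H]2[C@H](C1)[C@H]1[C@@H]3C(Cl)S(=O)(=O)C[C@@H]3[C@@H]21
F11 | step 13 | C9=C10 cyclobutene analogue of 18 (tetracyclo[6.4.0.0^2,7.0^3,6]dodec-4-ene core, otherwise as 18) | CC(C)(C)[Si](C)(C)OCCCCCCCC[C@H]1CC[C@@H]2[C@H](C1)[C@H]1[C@@H]3C=C[C@@H]3[C@@H]21
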